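Z, the substrate, goes over to J, and Q and G both take J in the three flasks below.

    Z ⇌ J (K1 = 0.057, k1 = 0.027 /s)
    Q + J ⇌ Q.J (K2 = 2.2 /M, k2 = 3.2 /M/s)
    G + J → G.J (k3 = 0.23 /M/s)
    Z + Q.J ⇌ Z.Q.J, settled at all times (K4 = 5.6 /M)
    2 Z → Z2 (k5 = 2.1 × 10⁻⁵ /M/s)

| flask | Z | Q | G | time | remark |
|---|---|---|---|---|---|
| eta | 0.50 M | 0.750 M | 0.450 M (fed, over 40 s) | 1.5 min | all else is in the flask from the start; the feed brings no volume worth counting |
| beta | 0.50 M (fed, over 40 s) | 0.750 M | 0.450 M | 1.5 min | all else is in the flask from the start; the feed brings no volume worth counting |
| gamma | 0.50 M | 0.750 M | 0.450 M | 1.5 min | everything together at the start |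

- the flask with the highest share of Q.J in Q.J plus G.J ("all alike" if they lie within 1.5 percentage points) (eta / beta / gamma / all alike)
- share of Q.J in Q.J plus G.J at the end, eta
- share of Q.J in Q.J plus G.J at the end, beta
- share of Q.J in Q.J plus G.J at the end, gamma

- percent here means Z units held: one Z.Q.J or Z2 counts as two
- what is said of Q.J includes Z.Q.J
- for a step with 2 of a species take k times the square, and two of it per event
- in an amount of Q.J, one Z.Q.J counts as one Q.J
- run time (eta): 1.5 min

**The puzzle.** With the concentrations as charged in gamma, Q takes J with a forward half-life of 0.29 s and G with one of 0.11 min, so Q looks 23.2 times quicker. Yet K2[Q] at the start of gamma is only 1.6. Step 2 runs back, and at its balance K2[Q] is the ratio of unbound Q.J to free J, while step 3 has no way back.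

**Our reckoning.** By step 1 alone, Z and J relax with a half-life of 1.38 s, far shorter than the run, so as our own estimate we take a pre-equilibrium, our plateau. With Q held at its charge and G.J left out, the balance of Z units gives [Z] = 0.333 M and [J] = 0.0190 M. In gamma, G falls as the exponential of minus k3 times [J] summed over time. Replacing that curve by the plateau gives 0.393, our exposure. So we reckon for gamma 0.146 M of G.J against 0.0897 M of Q.J, a share of 38.0 %. A feed delays the mean arrival of the fed species by half of 40 s, which in our reckoning cuts the exposure to 0.306 and lifts the share to 43.1 %. We use this for eta and beta alike, so our reckoning does not part them. Our balance leaves out the Z units that go into G.J, so we take these shares as high.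

**The forecast.** It names beta, with 36 % for eta, 37 % for beta and 30 % for gamma, since “Feeding either G or Z delays that drain and gives similar results”. Our shares stand above its figures.

**The result.** The flask with the highest share is beta: eta gives 36.8 %, beta 39.0 % and gamma 32.5 %. The forecast held.

**Exposure read.** Gamma keeps 74.2 % of its G, so its exposure was 0.298, less than our 0.393. Carried to a neighbour of gamma with 0.27 M of G, this exposure gives G.J at 13.9 % of the Z charged, and that flask reads 14.9 %. The gap between beta and gamma shrinks from 6.5 percentage points to 0.15 points once the backward run from Q.J to Q + J is taken away.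

The constants come from no measurement; the run is a simulation.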